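**Retrosynthetic overview**

1. Locants: tetralin C1 (isopropyl), C4 (methyl), C4a, C5 and C6 (OH), C7 (CHO), C8 (pyranonyl), C8a; pyranone O1', C2'–C6' with C3' on C8. The strategy rests on ring A: the two neighbouring oxygens on C5 and C6 are read as a methoxycarbene carbon (C5) bonded to a carbon monoxide carbon (C6), and C4a=C8a (held cis inside ring B) with C8=C7 as the diene that closes onto C6.
2. Ring B comes intact from (S)-carvone (C1 from carvone C5, C4 by equilibration to the trans ketone). Bromoformylation, alkyne homologation and syn-carboalumination give the (E)-dienyl bromide and from it the chromium methoxycarbene.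
3. Ring A: photochemical CO insertion (C5–C6) and six-electron electrocyclisation (C6–C7) give the catechol monoether with a C7 acetal and a C8 methyl.
4. Pyranone: the C8 methyl is carboxylated by ester-directed lateral lithiation and tied to C7 as an isochroman-3-one. C3' acetylation, dianion acylation with a cinnamoyl Weinreb amide and translactonisation form C2'–O1' and release C7–CH2OH.
5. Finish: oxidation to the C7 aldehyde and cleavage of four methyl ethers. Ring order: B (chiral pool), A (key step), temporary lactone, pyranone.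

Key step: step 8

Remark: the target structure assigns no configuration to the hindered C8–C3' axis, so none is controlled, and the C7 aldehyde is treated as the open form, not as a lactol with the C4' hydroxyl.

**Route**

Step 1
Reactants: 1 (S)-(+)-carvone
Product: 3 (2S,5S)-2-methyl-5-(propan-2-yl)cyclohexan-1-one (trans-carvomenthone), via isocarvomenthone 2 (not isolated)
Conditions: H2 (1 atm), 10% Pd/C, EtOAc, rt; then NaOMe (cat.), MeOH, rt
Reagents that add atoms: none
Why: Catalytic hydrogenation saturates both alkenes without touching carvone C5 (the later C1, R), and methoxide equilibration through the enolate should enrich the diequatorial trans epimer, so the C4 methyl centre is set under thermodynamic control.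

Step 2
Reactants: 3 trans-carvomenthone
Product: 5 (3S,6R)-2-bromo-3-methyl-6-(propan-2-yl)cyclohex-1-ene-1-carbaldehyde, via iminium bromide 4 (not isolated)
Conditions: PBr3, DMF, CHCl3, 0 °C to rt; then ice-water
Reagents that add atoms: N,N-dimethylformamide, CN(C)C=O; phosphorus tribromide, BrP(Br)Br; water, O
Why: Vilsmeier–Haack–Arnold bromoformylation takes place at the only α-methylene, so the formyl carbon becomes C8 on C8a and bromine marks C4a; the methyl centre is carried over from 3 in the trans (di-pseudoaxial) arrangement favoured next to the tetrasubstituted alkene, and epimer arising from residual 2 should be separable here by chromatography.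

Step 3
Reactants: 5 bromoenal
Product: 6 (3R,6S)-1-bromo-2-ethynyl-6-methyl-3-(propan-2-yl)cyclohex-1-ene
Conditions: dimethyl (1-diazo-2-oxopropyl)phosphonate, K2CO3, MeOH, 0 °C to rt
Reagents that add atoms: dimethyl (1-diazo-2-oxopropyl)phosphonate, CC(=O)C(=[N+]=[N-])P(=O)(OC)OC
Why: Ohira–Bestmann (Seyferth–Gilbert) homologation turns the aldehyde into the terminal alkyne under mild carbonate conditions that should leave the hindered vinyl bromide and both stereocentres untouched.

Step 4
Reactants: 6 bromo enyne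
Product: 9 (2E)-3-[(3S,6R)-2-bromo-3-methyl-6-(propan-2-yl)cyclohex-1-en-1-yl]but-2-en-1-ol, via alkenylalane 7 (not isolated), via lithium alanate 8 (not isolated)
Conditions: AlMe3, Cp2ZrCl2 (0.25 equiv), CH2Cl2, 0 °C to rt; evaporation; n-BuLi, hexane, 0 °C; (CH2O)n, THF, rt; aq. KNaC4H4O6
Reagents that add atoms: trimethylaluminium, C[Al](C)C; paraformaldehyde (as formaldehyde), C=O
Why: Zirconium-catalysed Negishi carboalumination adds methyl and aluminium syn across the terminal alkyne with methyl on the internal carbon C8, and the alanate is hydroxymethylated with retention, so CH2OH ends up trans to the ring (E) while n-BuLi is taken up by aluminium before it can exchange the vinyl bromide.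

Step 5
Reactants: 9 allylic alcohol
Product: 10 (2E)-3-[(3S,6R)-2-bromo-3-methyl-6-(propan-2-yl)cyclohex-1-en-1-yl]but-2-enal
Conditions: MnO2, CH2Cl2, rt
Reagents that add atoms: none
Why: MnO2 oxidises allylic alcohols selectively to enals without over-oxidation and should not disturb the E double bond.

Step 6
Reactants: 10 dienal
Product: 11 (3S,6R)-2-bromo-1-[(2E)-4,4-dimethoxybut-2-en-2-yl]-3-methyl-6-(propan-2-yl)cyclohex-1-ene
Conditions: HC(OMe)3, MeOH, pyridinium p-toluenesulfonate (cat.), rt; Et3N quench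
Reagents that add atoms: trimethyl orthoformate, COC(OC)OC; methanol, CO
Why: Acid-catalysed acetalisation with the orthoformate as water scavenger masks the aldehyde against the organolithium of the next step, and the weak pyridinium acid should preserve the E geometry.

Step 7
Reactants: 11 dienyl bromide acetal; 12 hexacarbonylchromium
Product: 15 pentacarbonyl{methoxy[(3R,6S)-2-[(2E)-4,4-dimethoxybut-2-en-2-yl]-6-methyl-3-(propan-2-yl)cyclohex-1-en-1-yl]methylidene}chromium, via vinyllithium 13 (not isolated), via lithium acylchromate 14 (not isolated)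
Conditions: t-BuLi (2 equiv), Et2O, −78 °C; Cr(CO)6, Et2O/THF, −78 °C to rt; then Me3OBF4, CH2Cl2, 0 °C
Reagents that add atoms: trimethyloxonium tetrafluoroborate, C[O+](C)C.F[B-](F)(F)F
Why: Bromine–lithium exchange gives the ring vinyllithium, which adds to a CO ligand of Cr(CO)6, and O-methylation of the acylchromate by the hard oxonium salt is the classical Fischer carbene synthesis, with the acetal inert throughout.

Step 8
Reactants: 15 dienyl(methoxy)carbene complex
Product: 18 (1R,4S)-7-(dimethoxymethyl)-5-methoxy-4,8-dimethyl-1-(propan-2-yl)-1,2,3,4-tetrahydronaphthalen-6-ol (overview locants), via dienylketene 16 (not isolated), via cyclohexadienone 17 (not isolated)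
Conditions: hν (medium-pressure Hg lamp, Pyrex), CO (1 atm), THF, rt; chromatography on Et3N-deactivated silica
Reagents that add atoms: none
Why: Irradiation into the metal-to-ligand charge-transfer band moves a CO ligand onto the carbene carbon and gives a chromium-bound dienylketene with the ketene carbon as C6 and the methoxy-bearing carbon as C5; a six-electron disrotatory electrocyclisation of the C6=C5–C4a=C8a–C8=C7 triene then joins C6 to C7, and enolisation of the cyclohexa-2,4-dienone gives the phenol while CO returns the metal as Cr(CO)6. The closest known reaction type is the photochemical carbonylative benzannulation of dienyl(alkoxy)carbene chromium complexes to ortho-alkoxyphenols. Ring A closes by this 6π electrocyclic mode; no stereocentre is created, because the sp3 carbon formed at C7 is lost on aromatisation and C1 and C4 are not involved. The step needs the two oxygens ortho, which follows from CO inserting at the carbene carbon, a cis central double bond, which ring B enforces at C4a=C8a, and hydrogen pointing inward at C7, which the E geometry from step 4 provides. The CO atmosphere should suppress the CO-free pathways of the carbene that lead to five-membered rings.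

Step 9
Reactants: 18 phenol acetal
Product: 20 (1R,4S)-5,6-dimethoxy-4,8-dimethyl-1-(propan-2-yl)-1,2,3,4-tetrahydronaphthalene-7-carbaldehyde, via dimethoxy acetal 19 (not isolated)
Conditions: MeI, K2CO3, acetone, reflux; then 1 M HCl, THF, rt
Reagents that add atoms: iodomethane, CI; water, O
Why: Williamson methylation of the phenol followed by aqueous acid hydrolysis of the electron-rich benzylic acetal should give the aldehyde, and methylating first avoids handling the labile ortho-hydroxy acetal.

Step 10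
Reactants: 20 aldehyde
Product: 21 (1R,4S)-5,6-dimethoxy-4,8-dimethyl-1-(propan-2-yl)-1,2,3,4-tetrahydronaphthalene-7-carboxylic acid
Conditions: NaClO2, NaH2PO4, 2-methyl-2-butene, t-BuOH/H2O, rt
Reagents that add atoms: sodium chlorite, [Na+].[O-]Cl=O
Why: Pinnick oxidation converts hindered, electron-rich aryl aldehydes into acids under buffered conditions, with the alkene removing hypochlorite before it can chlorinate the ring.

Step 11
Reactants: 21 acid
Product: 22 methyl (1R,4S)-5,6-dimethoxy-4,8-dimethyl-1-(propan-2-yl)-1,2,3,4-tetrahydronaphthalene-7-carboxylate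
Conditions: MeI, K2CO3, DMF, rt
Reagents that add atoms: iodomethane, CI
Why: Alkylation of the carboxylate at methyl (SN2) avoids the carbonyl addition step that makes Fischer esterification of di-ortho-substituted benzoic acids fail.

Step 12
Reactants: 22 ortho-toluate ester
Product: 24 2-[(1R,4S)-5,6-dimethoxy-7-(methoxycarbonyl)-4-methyl-1-(propan-2-yl)-1,2,3,4-tetrahydronaphthalen-8-yl]acetic acid, via benzylic lithium 23 (not isolated)
Conditions: LiN(iPr)2, THF, −78 °C; CO2 (g), −78 to 0 °C; 1 M HCl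
Reagents that add atoms: carbon dioxide, O=C=O
Why: Lateral lithiation of an ortho-toluate removes a proton from the C8 methyl, the only position acidified by conjugation with the C7 ester (whose two ortho substituents block self-condensation), and the benzylic anion is trapped by CO2.

Step 13
Reactants: 24 half-ester acid
Product: 26 isochroman-3-one in which C7–CH2–O–C(=O)–CH2–C8 forms a δ-lactone on the (1R,4S)-5,6-dimethoxy-4-methyl-1-(propan-2-yl)tetralin, via hydroxy acid 25 (not isolated)
Conditions: LiEt3BH, THF, 0 °C to rt; then 2 M HCl, rt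
Reagents that add atoms: none
Why: Triethylborohydride reduces the hindered aryl ester to the benzylic alcohol while the carboxylate, formed at once by deprotonation, resists hydride, and acidification closes the six-membered lactone (chemoselective ester reduction, then lactonisation).

Step 14
Reactants: 26 isochroman-3-one
Product: 28 C3'-acetyl isochroman-3-one (β-keto lactone, keto/enol mixture), via lithium enolate 27 (not isolated)
Conditions: LiN(SiMe3)2 (2.1 equiv), THF, −78 °C; AcCl, −78 to 0 °C; 1 M HCl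
Reagents that add atoms: acetyl chloride, CC(Cl)=O
Why: C-acylation of a lithium lactone enolate (crossed Claisen type) occurs at the only enolisable carbon, C3', the second equivalent of base keeps the more acidic product as its enolate, and the configuration at C3' is irrelevant because this carbon becomes sp2.

Step 15
Reactants: 29 (E)-3,4-dimethoxycinnamic acid
Product: 31 (E)-3-(3,4-dimethoxyphenyl)-N-methoxy-N-methylprop-2-enamide, via acylimidazole 30 (not isolated)
Conditions: 1,1'-carbonyldiimidazole, CH2Cl2, rt; then MeNHOMe·HCl, rt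
Reagents that add atoms: N,O-dimethylhydroxylamine hydrochloride, CNOC.Cl
Why: Activation of the acid as its acylimidazole and aminolysis give the Weinreb amide with the E alkene unchanged.

Step 16
Reactants: 28 C3'-acetyl isochroman-3-one; 31 Weinreb amide
Product: 34 3-[(1R,4S)-7-(hydroxymethyl)-5,6-dimethoxy-4-methyl-1-(propan-2-yl)-1,2,3,4-tetrahydronaphthalen-8-yl]-6-[(E)-2-(3,4-dimethoxyphenyl)ethenyl]-4-hydroxy-2H-pyran-2-one, via dilithium dianion 32 (not isolated), via dioxo lactone 33 (not isolated)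
Conditions: LiN(iPr)2 (2.3 equiv), THF, −78 to −20 °C; 31, −78 to 0 °C; 1 M HCl; then DBU, PhMe, 60 °C; 1 M HCl
Reagents that add atoms: none
Why: Acylation of a β-keto ester dianion at its terminal carbon by a Weinreb amide (whose chelated adduct prevents over-addition) gives the 3,5-dioxo lactone, and base-promoted enol lactonisation of the C6' enol oxygen onto C2' (6-exo-trig translactonisation) should be driven by formation of the acidic 4-hydroxy-2-pyranone anion and sets free the C7 hydroxymethyl group.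

Step 17
Reactants: 34 pyranone benzylic alcohol
Product: 35 (1R,4S)-8-{6-[(E)-2-(3,4-dimethoxyphenyl)ethenyl]-4-hydroxy-2-oxo-2H-pyran-3-yl}-5,6-dimethoxy-4-methyl-1-(propan-2-yl)-1,2,3,4-tetrahydronaphthalene-7-carbaldehyde
Conditions: MnO2, CH2Cl2, rt
Reagents that add atoms: none
Why: MnO2 oxidises the electron-rich benzylic alcohol to the aldehyde and should leave the styrene, the pyranone and the aryl ethers alone.

Step 18
Reactants: 35 tetramethyl ether aldehyde
Product: 36 Heimiomycin B
Conditions: BBr3, CH2Cl2, −78 to 0 °C; then H2O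
Reagents that add atoms: none
Why: Lewis-acid cleavage of the four aryl methyl ethers by BBr3, a method that tolerates ortho-hydroxy aryl aldehydes and styrylpyranones, should free both catechols without touching the benzylic stereocentres.

**Compound list**

1 | (S)-(+)-carvone | CC1=CC[C@@H](CC1=O)C(C)=C | starting material
2 | (2R,5S)-2-methyl-5-(propan-2-yl)cyclohexan-1-one (isocarvomenthone, cis) | CC(C)[C@H]1CC[C@@H](C)C(=O)C1 | intermediate
3 | (2S,5S)-2-methyl-5-(propan-2-yl)cyclohexan-1-one (carvomenthone, trans) | CC(C)[C@H]1CC[C@H](C)C(=O)C1 | intermediate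
4 | N-{[(3S,6R)-2-bromo-3-methyl-6-(propan-2-yl)cyclohex-1-en-1-yl]methylidene}-N-methylmethanaminium bromide | CC(C)[C@H]1CC[C@H](C)C(Br)=C1C=[N+](C)C.[Br-] | intermediate
5 | (3S,6R)-2-bromo-3-methyl-6-(propan-2-yl)cyclohex-1-ene-1-carbaldehyde | CC(C)[C@H]1CC[C@H](C)C(Br)=C1C=O | intermediate
6 | (3R,6S)-1-bromo-2-ethynyl-6-methyl-3-(propan-2-yl)cyclohex-1-ene | CC(C)[C@H]1CC[C@H](C)C(Br)=C1C#C | intermediate
7 | {(1E)-2-[(3S,6R)-2-bromo-3-methyl-6-(propan-2-yl)cyclohex-1-en-1-yl]prop-1-en-1-yl}dimethylalane | CC(C)[C@H]1CC[C@H](C)C(Br)=C1/C(C)=C/[Al](C)C | intermediate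
8 | lithium butyl{(1E)-2-[(3S,6R)-2-bromo-3-methyl-6-(propan-2-yl)cyclohex-1-en-1-yl]prop-1-en-1-yl}dimethylalanate | CC(C)[C@H]1CC[C@H](C)C(Br)=C1/C(C)=C/[Al-](C)(C)CCCC.[Li+] | intermediate
9 | (2E)-3-[(3S,6R)-2-bromo-3-methyl-6-(propan-2-yl)cyclohex-1-en-1-yl]but-2-en-1-ol | CC(C)[C@H]1CC[C@H](C)C(Br)=C1/C(C)=C/CO | intermediate
10 | (2E)-3-[(3S,6R)-2-bromo-3-methyl-6-(propan-2-yl)cyclohex-1-en-1-yl]but-2-enal | CC(C)[C@H]1CC[C@H](C)C(Br)=C1/C(C)=C/C=O | intermediate
11 | (3S,6R)-2-bromo-1-[(2E)-4,4-dimethoxybut-2-en-2-yl]-3-methyl-6-(propan-2-yl)cyclohex-1-ene | CC(C)[C@H]1CC[C@H](C)C(Br)=C1/C(C)=C/C(OC)OC | intermediate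
12 | hexacarbonylchromium | O=C=[Cr](=C=O)(=C=O)(=C=O)(=C=O)=C=O | starting material
13 | {(3R,6S)-2-[(2E)-4,4-dimethoxybut-2-en-2-yl]-6-methyl-3-(propan-2-yl)cyclohex-1-en-1-yl}lithium | CC(C)[C@H]1CC[C@H](C)C([Li])=C1/C(C)=C/C(OC)OC | intermediate
14 | lithium pentacarbonyl{[(3R,6S)-2-[(2E)-4,4-dimethoxybut-2-en-2-yl]-6-methyl-3-(propan-2-yl)cyclohex-1-en-1-yl]carbonyl}chromate | CC(C)[C@H]1CC[C@H](C)C(C([O-])=[Cr](=C=O)(=C=O)(=C=O)(=C=O)=C=O)=C1/C(C)=C/C(OC)OC.[Li+] | intermediate
15 | pentacarbonyl{methoxy[(3R,6S)-2-[(2E)-4,4-dimethoxybut-2-en-2-yl]-6-methyl-3-(propan-2-yl)cyclohex-1-en-1-yl]methylidene}chromium | CC(C)[C@H]1CC[C@H](C)C(C(OC)=[Cr](=C=O)(=C=O)(=C=O)(=C=O)=C=O)=C1/C(C)=C/C(OC)OC | intermediate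
16 | 2-methoxy-2-{(3R,6S)-2-[(2E)-4,4-dimethoxybut-2-en-2-yl]-6-methyl-3-(propan-2-yl)cyclohex-1-en-1-yl}ethen-1-one (dienylketene, chromium-bound in the flask, drawn metal-free) | CC(C)[C@H]1CC[C@H](C)C(C(OC)=C=O)=C1/C(C)=C/C(OC)OC | intermediate
17 | (1R,4S)-7-(dimethoxymethyl)-5-methoxy-4,8-dimethyl-1-(propan-2-yl)-2,3,4,7-tetrahydronaphthalen-6(1H)-one (C7 unassigned) | CC(C)[C@H]1CC[C@H](C)C2=C(OC)C(=O)C(C(OC)OC)C(C)=C12 | intermediate
18 | (1R,4S)-7-(dimethoxymethyl)-5-methoxy-4,8-dimethyl-1-(propan-2-yl)-1,2,3,4-tetrahydronaphthalen-6-ol | CC(C)[C@H]1CC[C@H](C)c2c(OC)c(O)c(C(OC)OC)c(C)c21 | intermediate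
19 | (1R,4S)-7-(dimethoxymethyl)-5,6-dimethoxy-4,8-dimethyl-1-(propan-2-yl)-1,2,3,4-tetrahydronaphthalene | CC(C)[C@H]1CC[C@H](C)c2c(OC)c(OC)c(C(OC)OC)c(C)c21 | intermediate
20 | (1R,4S)-5,6-dimethoxy-4,8-dimethyl-1-(propan-2-yl)-1,2,3,4-tetrahydronaphthalene-7-carbaldehyde | CC(C)[C@H]1CC[C@H](C)c2c(OC)c(OC)c(C=O)c(C)c21 | intermediate
21 | (1R,4S)-5,6-dimethoxy-4,8-dimethyl-1-(propan-2-yl)-1,2,3,4-tetrahydronaphthalene-7-carboxylic acid | CC(C)[C@H]1CC[C@H](C)c2c(OC)c(OC)c(C(=O)O)c(C)c21 | intermediate
22 | methyl (1R,4S)-5,6-dimethoxy-4,8-dimethyl-1-(propan-2-yl)-1,2,3,4-tetrahydronaphthalene-7-carboxylate | CC(C)[C@H]1CC[C@H](C)c2c(OC)c(OC)c(C(=O)OC)c(C)c21 | intermediate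
23 | C8 benzylic lithium derivative of 22 (ortho-quinodimethane enolate) | CC(C)[C@H]1CC[C@H](C)c2c(OC)c(OC)c(C(=O)OC)c(C[Li])c21 | intermediate
24 | 2-[(1R,4S)-5,6-dimethoxy-7-(methoxycarbonyl)-4-methyl-1-(propan-2-yl)-1,2,3,4-tetrahydronaphthalen-8-yl]acetic acid | CC(C)[C@H]1CC[C@H](C)c2c(OC)c(OC)c(C(=O)OC)c(CC(=O)O)c21 | intermediate
25 | 2-[(1R,4S)-7-(hydroxymethyl)-5,6-dimethoxy-4-methyl-1-(propan-2-yl)-1,2,3,4-tetrahydronaphthalen-8-yl]acetic acid | CC(C)[C@H]1CC[C@H](C)c2c(OC)c(OC)c(CO)c(CC(=O)O)c21 | intermediate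
26 | isochroman-3-one (δ-lactone of 25, C7–CH2–O–C(=O)–CH2–C8) | CC(C)[C@H]1CC[C@H](C)c2c(OC)c(OC)c3COC(=O)Cc3c21 | intermediate
27 | lithium enolate of 26 | CC(C)[C@H]1CC[C@H](C)c2c(OC)c(OC)c3COC(O[Li])=Cc3c21 | intermediate
28 | C3'-acetyl derivative of 26 (C3' unassigned, enolisable) | CC(C)[C@H]1CC[C@H](C)c2c(OC)c(OC)c3COC(=O)C(C(C)=O)c3c21 | intermediate
29 | (E)-3,4-dimethoxycinnamic acid | COc1ccc(/C=C/C(=O)O)cc1OC | starting material
30 | (E)-3-(3,4-dimethoxyphenyl)-1-(1H-imidazol-1-yl)prop-2-en-1-one | COc1ccc(/C=C/C(=O)n2ccnc2)cc1OC | intermediate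
31 | (E)-3-(3,4-dimethoxyphenyl)-N-methoxy-N-methylprop-2-enamide | COc1ccc(/C=C/C(=O)N(C)OC)cc1OC | intermediate
32 | dilithium dianion of 28 (lactone enolate and terminal ketone enolate) | CC(C)[C@H]1CC[C@H](C)c2c(OC)c(OC)c3COC(O[Li])=C(C(=C)O[Li])c3c21 | intermediate
33 | C3'-[(E)-5-(3,4-dimethoxyphenyl)-3-oxopent-4-enoyl] derivative of 26 | CC(C)[C@H]1CC[C@H](C)c2c(OC)c(OC)c3COC(=O)C(C(=O)CC(=O)/C=C/c4ccc(OC)c(OC)c4)c3c21 | intermediate
34 | 3-[(1R,4S)-7-(hydroxymethyl)-5,6-dimethoxy-4-methyl-1-(propan-2-yl)-1,2,3,4-tetrahydronaphthalen-8-yl]-6-[(E)-2-(3,4-dimethoxyphenyl)ethenyl]-4-hydroxy-2H-pyran-2-one | CC(C)[C@H]1CC[C@H](C)c2c(OC)c(OC)c(CO)c(-c3c(O)cc(/C=C/c4ccc(OC)c(OC)c4)oc3=O)c21 | intermediate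
35 | C7 aldehyde of 34 | CC(C)[C@H]1CC[C@H](C)c2c(OC)c(OC)c(C=O)c(-c3c(O)cc(/C=C/c4ccc(OC)c(OC)c4)oc3=O)c21 | intermediate
36 | Heimiomycin B | CC(C)[C@H]1CC[C@H](C)c2c(O)c(O)c(C=O)c(-c3c(O)cc(/C=C/c4ccc(O)c(O)c4)oc3=O)c21 | target

**Totals and risks**

Total step count: 18. Longest linear sequence: 17 steps (steps 1–14 and 16–18).

Step 8. After CO insertion the ketene may fail to reach the folded geometry needed for closure, because the C8 methyl and the C1 isopropyl crowd the C8a–C8 bond. The carbene may instead lose CO and collapse to five-membered-ring or demetalated products. The fallback makes the same dienylketene without chromium and sets out from bromide 11. Its vinyllithium 13 is added to ethyl glyoxylate to give the α-hydroxy ester F1. O-Methylation with Ag2O and MeI gives the α-methoxy ester F2, and LiOH gives the acid F3. Heating F3 with Ac2O and NaOAc should form the mixed anhydride, eliminate to metal-free ketene 16 and close through 17; the phenol is acetylated in the flask to the aryl acetate F4. K2CO3 in MeOH removes the acetate, and the route is rejoined at 18.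

Step 16. Acylation of the dianion may be slow beside the crowded C3'. The acyl transfer that opens the δ-lactone may also stall or revert, because the freed benzylic alkoxide stays tethered next to C2'. The fallback uses an open-chain ester with a silyl-protected alcohol and sets out from 26. LiOH opens 26 to the carboxylate of 25, and TBSCl with imidazole silylates both oxygens to the bis-silyl compound F5. K2CO3 in aqueous MeOH cleaves the silyl ester to the acid F6, and TMSCHN2 gives the methyl ester F7. LiN(SiMe3)2 forms the lithium enolate F8, which AcCl converts into the β-keto ester F9. LiN(iPr)2 gives the dianion F10, which 31 acylates to the 3,5-dioxo ester F11. DBU in hot toluene closes F11 with irreversible loss of methanol to the silyl-protected pyranone F12. HF·pyridine removes the silyl group, and the route is rejoined at 34.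

Step 4. Carbometalation of an alkyne flanked by a tetrasubstituted bromoalkene may be slow or lose regiocontrol, and the alanate may transfer butyl in place of the alkenyl group. The fallback builds the trisubstituted alkene by carbonyl olefination and sets out from 5, bypassing steps 3 and 4. MeMgBr adds to 5 to give the carbinol F13, and Dess–Martin periodinane gives the methyl ketone F14. Horner–Wadsworth–Emmons olefination with triethyl phosphonoacetate and NaH in refluxing THF should give mainly the (E)-enoate F15, with the minor Z isomer removed by chromatography. iBu2AlH reduction of F15 rejoins the route at 9.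

**Further compounds**

F1 | step 8 | ethyl 2-hydroxy-2-{(3R,6S)-2-[(2E)-4,4-dimethoxybut-2-en-2-yl]-6-methyl-3-(propan-2-yl)cyclohex-1-en-1-yl}acetate | CC(C)[C@H]1CC[C@H](C)C(C(O)C(=O)OCC)=C1/C(C)=C/C(OC)OC
F2 | step 8 | ethyl 2-methoxy-2-{(3R,6S)-2-[(2E)-4,4-dimethoxybut-2-en-2-yl]-6-methyl-3-(propan-2-yl)cyclohex-1-en-1-yl}acetate | CC(C)[C@H]1CC[C@H](C)C(C(OC)C(=O)OCC)=C1/C(C)=C/C(OC)OC
F3 | step 8 | 2-methoxy-2-{(3R,6S)-2-[(2E)-4,4-dimethoxybut-2-en-2-yl]-6-methyl-3-(propan-2-yl)cyclohex-1-en-1-yl}acetic acid | CC(C)[C@H]1CC[C@H](C)C(C(OC)C(=O)O)=C1/C(C)=C/C(OC)OC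
F4 | step 8 | C6 acetate of 18 | CC(C)[C@H]1CC[C@H](C)c2c(OC)c(OC(C)=O)c(C(OC)OC)c(C)c21
F5 | step 16 | bis(tert-butyldimethylsilyl) derivative of 25 (silyl ether and silyl ester) | CC(C)[C@H]1CC[C@H](C)c2c(OC)c(OC)c(CO[Si](C)(C)C(C)(C)C)c(CC(=O)O[Si](C)(C)C(C)(C)C)c21
F6 | step 16 | tert-butyldimethylsilyl ether of 25 (free acid) | CC(C)[C@H]1CC[C@H](C)c2c(OC)c(OC)c(CO[Si](C)(C)C(C)(C)C)c(CC(=O)O)c21
F7 | step 16 | methyl ester of F6 | CC(C)[C@H]1CC[C@H](C)c2c(OC)c(OC)c(CO[Si](C)(C)C(C)(C)C)c(CC(=O)OC)c21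
F8 | step 16 | lithium enolate of F7 | CC(C)[C@H]1CC[C@H](C)c2c(OC)c(OC)c(CO[Si](C)(C)C(C)(C)C)c(C=C(O[Li])OC)c21
F9 | step 16 | C3'-acetyl derivative of F7 (β-keto ester) | CC(C)[C@H]1CC[C@H](C)c2c(OC)c(OC)c(CO[Si](C)(C)C(C)(C)C)c(C(C(C)=O)C(=O)OC)c21
F10 | step 16 | dilithium dianion of F9 | CC(C)[C@H]1CC[C@H](C)c2c(OC)c(OC)c(CO[Si](C)(C)C(C)(C)C)c(C(C(=C)O[Li])=C(O[Li])OC)c21
F11 | step 16 | methyl 2-aryl-7-(3,4-dimethoxyphenyl)-3,5-dioxohept-6-enoate with the silyl ether (3,5-dioxo ester) | CC(C)[C@H]1CC[C@H](C)c2c(OC)c(OC)c(CO[Si](C)(C)C(C)(C)C)c(C(C(=O)OC)C(=O)CC(=O)/C=C/c3ccc(OC)c(OC)c3)c21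
F12 | step 16 | tert-butyldimethylsilyl ether of 34 | CC(C)[C@H]1CC[C@H](C)c2c(OC)c(OC)c(CO[Si](C)(C)C(C)(C)C)c(-c3c(O)cc(/C=C/c4ccc(OC)c(OC)c4)oc3=O)c21
F13 | step 4 | 1-[(3S,6R)-2-bromo-3-methyl-6-(propan-2-yl)cyclohex-1-en-1-yl]ethan-1-ol | CC(C)[C@H]1CC[C@H](C)C(Br)=C1C(C)O
F14 | step 4 | 1-[(3S,6R)-2-bromo-3-methyl-6-(propan-2-yl)cyclohex-1-en-1-yl]ethan-1-one | CC(C)[C@H]1CC[C@H](C)C(Br)=C1C(C)=O
F15 | step 4 | ethyl (2E)-3-[(3S,6R)-2-bromo-3-methyl-6-(propan-2-yl)cyclohex-1-en-1-yl]but-2-enoate | CC(C)[C@H]1CC[C@H](C)C(Br)=C1/C(C)=C/C(=O)OCC
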